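The bond broken in the retrosynthesis is C7a=C12a, the C2=C3 bond of the pyrrole ring of indole B (N12, C12a, C7a, C7b, C11a). In an ortho-acyl anilide both of these carbons are carbonyl carbons. A titanium-mediated reductive oxo-amide coupling joins them in one operation, closes ring B and gives the 2,2'-biindole, so no metal-catalysed biaryl coupling next to the aryl bromide is needed. The precursor is the 6-bromoindole-2-carboxanilide of 1-(2-aminophenyl)-3-silyloxypropan-1-one: its ketone carbon becomes C7a, its amide carbon C12a, and the silyloxyethyl arm later supplies C6 and C7. Afterwards C13 is acylated, ring C is closed at N5 by a Mitsunobu reaction, and C6–C7 is dehydrogenated.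

Key step: step 5

Remark: the target has no stereogenic element, so no enantiocontrol is needed (carbinol 4 is racemic and its centre is removed in step 2); atom labels follow 12H-pyrido[1,2-a:3,4-b']diindole numbering.

Step 1
Reactants: 1 1-iodo-2-nitrobenzene; 2 3-(tert-butyldimethylsilyloxy)propanal
Product: 4 rac-3-(tert-butyldimethylsilyloxy)-1-(2-nitrophenyl)propan-1-ol, via 2-nitrophenylmagnesium chloride 3 (not isolated)
Conditions: PhMgCl (1.05 equiv), THF, −40 °C, 10 min; then 2, −40 → −20 °C; aq. NH4Cl
Reagents that add atoms: none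
Why: Iodine–magnesium exchange on the ortho-nitro iodide (Knochel-type) is fast at −40 °C, where the chelated aryl Grignard reagent does not attack the nitro group, and Grignard 1,2-addition to the aldehyde follows; the carbinol centre forms as a racemate and is erased in step 2.

Step 2
Reactants: 4 rac-3-(tert-butyldimethylsilyloxy)-1-(2-nitrophenyl)propan-1-ol
Product: 5 3-(tert-butyldimethylsilyloxy)-1-(2-nitrophenyl)propan-1-one
Conditions: Dess–Martin periodinane, CH2Cl2, 0 °C → rt
Reagents that add atoms: none
Why: Dess–Martin oxidation of a secondary benzylic alcohol runs under near-neutral conditions, so the primary silyl ether and the nitro group should survive and no base is present that could expel silanolate from the β-silyloxy ketone.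

Step 3
Reactants: 5 3-(tert-butyldimethylsilyloxy)-1-(2-nitrophenyl)propan-1-one
Product: 6 1-(2-aminophenyl)-3-(tert-butyldimethylsilyloxy)propan-1-one
Conditions: H2 (1 atm), 10% Pd/C, EtOAc, rt
Reagents that add atoms: none
Why: Catalytic hydrogenation reduces an aromatic nitro group much faster than an aryl ketone, no halogen is present yet, the neutral medium spares the silyl ether, and any anthranil formed in passing would be hydrogenolysed to the same amino ketone.

Step 4
Reactants: 7 6-bromo-1H-indole-2-carboxylic acid; 6 1-(2-aminophenyl)-3-(tert-butyldimethylsilyloxy)propan-1-one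
Product: 9 6-bromo-N-{2-[3-(tert-butyldimethylsilyloxy)propanoyl]phenyl}-1H-indole-2-carboxamide, via 6-bromo-1H-indole-2-carbonyl chloride 8 (not isolated)
Conditions: 7, (COCl)2, cat. DMF, CH2Cl2, 0 °C → rt; evaporate; then 6, pyridine, CH2Cl2, 0 °C → rt
Reagents that add atoms: none
Why: N-acylation with an acid chloride (formed under Vilsmeier catalysis) is chosen because the hydrogen-bonded ortho-acyl aniline is a weak nucleophile, and pyridine takes up the HCl so that the silyl ether is kept.

Step 5
Reactants: 9 6-bromo-N-{2-[3-(tert-butyldimethylsilyloxy)propanoyl]phenyl}-1H-indole-2-carboxamide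
Product: 10 6-bromo-3'-[2-(tert-butyldimethylsilyloxy)ethyl]-1H,1'H-2,2'-biindole
Conditions: TiCl3 (4 equiv), Zn dust (8 equiv), THF, reflux; filtration through silica
Reagents that add atoms: none
Why: Low-valent titanium reduces the aryl ketone to a titanium-bound ketyl (or dianion) whose carbon, the future C7a, adds to the carbonyl carbon of the ortho anilide, the future C12a; the oxophilic metal then removes both oxygens from the cyclic titanium alkoxide and leaves the C7a=C12a bond of an aromatic pyrrole. The closest known reaction type is the titanium-mediated oxo-amide coupling to indoles (Fürstner indole synthesis, a McMurry-type reaction), in which N–H amides, aryl halides and silyl ethers are established spectators. Ring B (N12, C12a, C7a, C7b, C11a) closes in a 5-exo-trig mode, since the attacked C=O lies outside the forming five-membered ring. No stereocentre is formed. The step needs reduction of the ketone in preference to the amide, the aryl C–Br bond and the silyl ether, and ring closure in preference to intermolecular pinacol coupling: the ketone is the only function reducible under these conditions, the ortho arrangement holds exactly one amide carbonyl within bonding distance of the ketyl, and the silyloxy group is a poor leaving group two carbons away from the ketone. Aromatisation of the new pyrrole makes the deoxygenation irreversible.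

Step 6
Reactants: 10 6-bromo-3'-[2-(tert-butyldimethylsilyloxy)ethyl]-1H,1'H-2,2'-biindole
Product: 13 methyl 2-{6-bromo-2-[3-(2-hydroxyethyl)-1H-indol-2-yl]-1H-indol-3-yl}-2-oxoacetate, via indol-3-ylglyoxylyl chloride 11 (not isolated), via silyl-protected methyl ester 12 (not isolated)
Conditions: (COCl)2 (1.05 equiv), Et2O–CH2Cl2, 0 °C; then MeOH (excess), 0 °C → rt; aq. NaHCO3
Reagents that add atoms: oxalyl chloride, O=C(Cl)C(Cl)=O; methanol, CO
Why: Uncatalysed Friedel–Crafts-type acylation by oxalyl chloride occurs at the only unsubstituted indole β-position (the future C13), methanol converts the acid chloride into the methyl ester, and the HCl so generated in methanol should cleave the primary silyl ether in the same pot (the acyl chloride/methanol type of desilylation); any acylation at the neighbouring N–H would be undone by the methanolysis.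

Step 7
Reactants: 13 methyl 2-{6-bromo-2-[3-(2-hydroxyethyl)-1H-indol-2-yl]-1H-indol-3-yl}-2-oxoacetate
Product: 14 methyl 2-(3-bromo-6,7-dihydro-12H-pyrido[1,2-a:3,4-b']diindol-13-yl)-2-oxoacetate
Conditions: PPh3, DIAD, THF, 0 °C → rt
Reagents that add atoms: none
Why: Intramolecular Mitsunobu N-alkylation should close ring C by 6-exo-tet displacement, because the 3-glyoxylyl group brings the adjacent indole N–H (the future N5) into the Mitsunobu acidity range and blocks the competing carbon nucleophile C13, and the N12–H···O=C hydrogen bond holds the biaryl rotamer that places this nitrogen next to the activated primary carbon.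

Step 8
Reactants: 14 methyl 2-(3-bromo-6,7-dihydro-12H-pyrido[1,2-a:3,4-b']diindol-13-yl)-2-oxoacetate
Product: 15 methyl 2-(3-bromo-12H-pyrido[1,2-a:3,4-b']diindol-13-yl)-2-oxoacetate (target)
Conditions: DDQ (1.1 equiv), anhydrous 1,4-dioxane, rt → 60 °C
Reagents that add atoms: none
Why: In this quinone dehydrogenation DDQ abstracts hydride from C7, which is benzylic to C7a of the electron-rich indole B, and loss of the C6 proton then gives the C6=C7 bond; the keto ester at C13 keeps the other indole from reacting with the quinone.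

Compound list
1 | 1-iodo-2-nitrobenzene | O=[N+]([O-])c1ccccc1I | starting material
2 | 3-(tert-butyldimethylsilyloxy)propanal | CC(C)(C)[Si](C)(C)OCCC=O | starting material
3 | 2-nitrophenylmagnesium chloride | O=[N+]([O-])c1ccccc1[Mg]Cl | intermediate
4 | rac-3-(tert-butyldimethylsilyloxy)-1-(2-nitrophenyl)propan-1-ol | CC(C)(C)[Si](C)(C)OCCC(O)c1ccccc1[N+](=O)[O-] | intermediate
5 | 3-(tert-butyldimethylsilyloxy)-1-(2-nitrophenyl)propan-1-one | CC(C)(C)[Si](C)(C)OCCC(=O)c1ccccc1[N+](=O)[O-] | intermediate
6 | 1-(2-aminophenyl)-3-(tert-butyldimethylsilyloxy)propan-1-one | CC(C)(C)[Si](C)(C)OCCC(=O)c1ccccc1N | intermediate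
7 | 6-bromo-1H-indole-2-carboxylic acid | O=C(O)c1cc2ccc(Br)cc2[nH]1 | starting material
8 | 6-bromo-1H-indole-2-carbonyl chloride | O=C(Cl)c1cc2ccc(Br)cc2[nH]1 | intermediate
9 | 6-bromo-N-{2-[3-(tert-butyldimethylsilyloxy)propanoyl]phenyl}-1H-indole-2-carboxamide | CC(C)(C)[Si](C)(C)OCCC(=O)c1ccccc1NC(=O)c1cc2ccc(Br)cc2[nH]1 | intermediate
10 | 6-bromo-3'-[2-(tert-butyldimethylsilyloxy)ethyl]-1H,1'H-2,2'-biindole | CC(C)(C)[Si](C)(C)OCCc1c(-c2cc3ccc(Br)cc3[nH]2)[nH]c2ccccc12 | intermediate
11 | 2-{6-bromo-2-[3-(2-(tert-butyldimethylsilyloxy)ethyl)-1H-indol-2-yl]-1H-indol-3-yl}-2-oxoacetyl chloride | CC(C)(C)[Si](C)(C)OCCc1c(-c2c(C(=O)C(=O)Cl)c3ccc(Br)cc3[nH]2)[nH]c2ccccc12 | intermediate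
12 | methyl 2-{6-bromo-2-[3-(2-(tert-butyldimethylsilyloxy)ethyl)-1H-indol-2-yl]-1H-indol-3-yl}-2-oxoacetate | CC(C)(C)[Si](C)(C)OCCc1c(-c2c(C(=O)C(=O)OC)c3ccc(Br)cc3[nH]2)[nH]c2ccccc12 | intermediate
13 | methyl 2-{6-bromo-2-[3-(2-hydroxyethyl)-1H-indol-2-yl]-1H-indol-3-yl}-2-oxoacetate | OCCc1c(-c2c(C(=O)C(=O)OC)c3ccc(Br)cc3[nH]2)[nH]c2ccccc12 | intermediate
14 | methyl 2-(3-bromo-6,7-dihydro-12H-pyrido[1,2-a:3,4-b']diindol-13-yl)-2-oxoacetate | COC(=O)C(=O)c1c2ccc(Br)cc2n2CCc3c4ccccc4[nH]c3-c12 | intermediate
15 | methyl 2-(3-bromo-12H-pyrido[1,2-a:3,4-b']diindol-13-yl)-2-oxoacetate | COC(=O)C(=O)c1c2ccc(Br)cc2n2ccc3c4ccccc4[nH]c3c12 | target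

Total step count: 8
Longest linear sequence: 8 steps (1 and 2 to 15; acid 7 enters unchanged in step 4)

Steps most likely to fail

Step 5. The ketyl may be reduced further to the carbinol or couple intermolecularly before it reaches the amide, the Lewis-acidic titanium and zinc salts may strip the silyl ether, and slow hydrodebromination is possible. The fallback sets out from 9 and returns at 10, forming the same C7a=C12a bond without a reducing metal. NaBH4 in MeOH should reduce the ketone to the benzylic alcohol rac-6-bromo-N-{2-[3-(tert-butyldimethylsilyloxy)-1-hydroxypropyl]phenyl}-1H-indole-2-carboxamide F1. Ph3P·HBr in MeCN should convert it into the phosphonium salt rac-{1-[2-(6-bromo-1H-indole-2-carboxamido)phenyl]-3-(tert-butyldimethylsilyloxy)propyl}triphenylphosphonium bromide F2. t-BuOK in hot toluene should then give an intramolecular Wittig reaction of the ylide with the anilide carbonyl (Wittig–Madelung indole synthesis), leading to 10.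

Step 7. The activated alcohol may be captured by the reduced azodicarboxylate, or displacement may stall if the N–H is not deprotonated by the betaine. The fallback sets out from 10 and returns at 14, closing ring C before C13 is acylated. TBAF in THF should give 2-[2-(6-bromo-1H-indol-2-yl)-1H-indol-3-yl]ethanol F3, and MsCl/Et3N the sulfonate 2-[2-(6-bromo-1H-indol-2-yl)-1H-indol-3-yl]ethyl methanesulfonate F4. t-BuOK in DMF at 0 °C should give 3-bromo-6,7-dihydro-12H-pyrido[1,2-a:3,4-b']diindole F5, since ionic potassium indolides alkylate at nitrogen. Oxalyl chloride then acylates C13 to 2-(3-bromo-6,7-dihydro-12H-pyrido[1,2-a:3,4-b']diindol-13-yl)-2-oxoacetyl chloride F6, and methanol gives 14.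

Step 8. Hydride abstraction from the acyl-deactivated ring system may be incomplete, the product may be oxidised further, or traces of water may lead to oxygenation at C7. The fallback sets out from 13 and returns at 15, replacing steps 7 and 8 by a condensation that needs no dehydrogenation. Buffered Dess–Martin oxidation should give the aldehyde methyl 2-{6-bromo-2-[3-(2-oxoethyl)-1H-indol-2-yl]-1H-indol-3-yl}-2-oxoacetate F7. Its acidic indole N–H adds to the aldehyde to give the cyclic hemiaminal rac-methyl 2-(3-bromo-6-hydroxy-6,7-dihydro-12H-pyrido[1,2-a:3,4-b']diindol-13-yl)-2-oxoacetate F8. Catalytic TsOH in toluene over molecular sieves should dehydrate it to the C6=C7 compound 15; with C13 already substituted, only nitrogen can condense.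

Further compounds
F1 | step 5 | rac-6-bromo-N-{2-[3-(tert-butyldimethylsilyloxy)-1-hydroxypropyl]phenyl}-1H-indole-2-carboxamide | CC(C)(C)[Si](C)(C)OCCC(O)c1ccccc1NC(=O)c1cc2ccc(Br)cc2[nH]1
F2 | step 5 | rac-{1-[2-(6-bromo-1H-indole-2-carboxamido)phenyl]-3-(tert-butyldimethylsilyloxy)propyl}triphenylphosphonium bromide | CC(C)(C)[Si](C)(C)OCCC(c1ccccc1NC(=O)c1cc2ccc(Br)cc2[nH]1)[P+](c1ccccc1)(c1ccccc1)c1ccccc1.[Br-]
F3 | step 7 | 2-[2-(6-bromo-1H-indol-2-yl)-1H-indol-3-yl]ethanol | OCCc1c(-c2cc3ccc(Br)cc3[nH]2)[nH]c2ccccc12
F4 | step 7 | 2-[2-(6-bromo-1H-indol-2-yl)-1H-indol-3-yl]ethyl methanesulfonate | CS(=O)(=O)OCCc1c(-c2cc3ccc(Br)cc3[nH]2)[nH]c2ccccc12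
F5 | step 7 | 3-bromo-6,7-dihydro-12H-pyrido[1,2-a:3,4-b']diindole | Brc1ccc2cc3-c4[nH]c5ccccc5c4CCn3c2c1
F6 | step 7 | 2-(3-bromo-6,7-dihydro-12H-pyrido[1,2-a:3,4-b']diindol-13-yl)-2-oxoacetyl chloride | O=C(Cl)C(=O)c1c2ccc(Br)cc2n2CCc3c4ccccc4[nH]c3-c12
F7 | step 8 | methyl 2-{6-bromo-2-[3-(2-oxoethyl)-1H-indol-2-yl]-1H-indol-3-yl}-2-oxoacetate | O=CCc1c(-c2c(C(=O)C(=O)OC)c3ccc(Br)cc3[nH]2)[nH]c2ccccc12
F8 | step 8 | rac-methyl 2-(3-bromo-6-hydroxy-6,7-dihydro-12H-pyrido[1,2-a:3,4-b']diindol-13-yl)-2-oxoacetate | COC(=O)C(=O)c1c2ccc(Br)cc2n2C(O)Cc3c4ccccc4[nH]c3-c12
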